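(The runs are simulated with constants of no real substance, and the scatter is random.)

Which of the four flasks holds the most left-handed product at the end, and how much does it hold?

all flasks: left-handed substrate 0.10 M; right-handed substrate 0.10 M

| run | coupling partner | free catalyst | temperature | remark | time |
|---|---|---|---|---|---|
| alpha | 1.5 equiv | 0.3 mol% | 35 °C | run made earlier |  |
| alder | 1.50 equiv | 0.2 mol% | 35 °C |  | 30 h |
| oak | 1.50 equiv | 0.2 mol% | −25 °C |  | 30 h |
| larch | 1.50 equiv | 0.2 mol% | 65 °C |  | 30 h |
| maple | 1.50 equiv | 0.2 mol% | 5 °C |  | 30 h |

alpha run (percent of the left-handed substrate and right-handed substrate together charged)

| time / h | left-handed product / % |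
|---|---|
| 0.500 | 8 |
| 0.667 | 10 |
| 1.00 | 10 |
| 1.50 | 17 |
| 2.50 | 20 |
| 4.00 | 22 |
| 6.00 | 27 |

(readings scatter by 2 percentage points)

- free catalyst is single-handed; left-handed substrate and right-handed substrate are mirror images of each other, charged as a racemate, each of them at the stated concentration
- the earlier runs were read with a standard deviation of 2 percentage points
- steps thought possible: free catalyst -> spent catalyst A; 2 coupling partner -> self-condensation product; free catalyst -> spent catalyst B; coupling partner + free catalyst + left-handed substrate -> free catalyst + left-handed product; coupling partner + free catalyst + right-handed substrate -> free catalyst + right-handed product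
- the earlier runs do not show what temperature does; that part of a forecast is a guess
- no earlier run changes the charge of free catalyst; that part of a forecast is a guess

- the flask with the highest amount of left-handed product, in percent of the left-handed substrate and right-handed substrate together charged ("all alike" if they lie within 1.5 percentage points) (alder / oak / larch / maple / all alike)
- final left-handed product, as a percentage of the left-handed substrate and right-handed substrate together charged, in alder
- final left-handed product, as a percentage of the left-handed substrate and right-handed substrate together charged, in oak
- final left-handed product, as a percentage of the left-handed substrate and right-handed substrate together charged, in larch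
- final left-handed product, as a percentage of the left-handed substrate and right-handed substrate together charged, in maple

**What is the ceiling?** The left-handed substrate is half of what the percentages count, so left-handed product stops at 50 %.

**What do you plot?** I plot what I call the reach: ln(ceiling/(ceiling − product)). Left-handed substrate goes at k[coupling partner][free catalyst][left-handed substrate], which is pseudo-first-order at each moment, so the reach adds up k[coupling partner][free catalyst] over time. In alpha it stands at 0.416 after 1.50 h and at 0.777 after 6.00 h.

**Why does alpha slow down?** I see two candidates. If free catalyst dies at a first-order pace, the reach levels off. If coupling partner is lost to its own second-order condensation, that loss slows as [coupling partner] falls, [coupling partner] thins roughly as one over time, and the reach grows with ln(time). With a scatter of 2 percentage points in the readings I don't try to separate these on so few points, but I commit to the second.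

**So what do you carry forward?** I carry the gain, the reach added per unit of ln(time), which reads 0.260 from those two scattered alpha readings.

**And alder?** It has alpha's temperature, so at alpha's loading the reach at 30 h would be 1.20. Alder carries 0.667 of that loading, and if reach follows the catalyst, that makes 0.797, or 27.5 %.

**Where is that weak?** The stretch from 6.00 h to 30 h lies beyond the readings, and the scaling with catalyst is a guess. No earlier run shows temperature, so I have no reckoning of my own for oak, larch or maple.

The forecast names alder. Of the slowing in alpha it says “the catalyst is dying”. It gives 24 % for alder (range 19 % to 30 %), 2 % for oak, 18 % for larch and 17 % for maple. My alder figure is higher than its figure.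

Alder gave 33.6 %, the most of the flasks, with oak at 8.23 %, larch at 15.8 % and maple at 28.8 %. At 30.0 h alder still held 75.1 % of its free catalyst and 4.77 % of its coupling partner. The gain, scaled to alder's loading and started from alder's 30.2 % of left-handed product at 15.0 h, gives 32.5 % at 30.0 h, against the 33.6 % found.

    free catalyst → spent catalyst A (k = 4.70 × 10⁻⁵ h⁻¹, Ea = 121 kJ mol⁻¹)
    2 coupling partner → self-condensation product (k = 0.770 M⁻¹ h⁻¹, Ea = 69.0 kJ mol⁻¹)
    free catalyst → spent catalyst B (k = 0.00950 h⁻¹, Ea = 116 kJ mol⁻¹)
    coupling partner + free catalyst + left-handed substrate → free catalyst + left-handed product (k = 7000 M⁻² h⁻¹, Ea = 37.0 kJ mol⁻¹)
    coupling partner + free catalyst + right-handed substrate → free catalyst + right-handed product (k = 64.0 M⁻² h⁻¹, Ea = 41.0 kJ mol⁻¹)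
    (constants at 35 °C)

Now take alder with 0.05 mol% of free catalyst, all else the same. The reach from alpha scales to 0.199, which means 9.02 % of left-handed product. That flask gives 15.3 %.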